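**Strategy.** The pyranone ring is closed last by making the C2–C3 bond. C2, the O1–CH2 carbon, is treated as the methyl group of an ordinary aryl methyl ether. C3, benzylic to ring B and α to the C4 ketone, is treated as a donor/acceptor carbene carbon. A chiral dirhodium(II) catalyst should turn an acyclic α-diazo deoxybenzoin, carrying a 2,4-dimethoxy-5-prenylphenyl ketone and a silyl-protected 2-hydroxy-4-methoxyphenyl group, into the isoflavanone by enantioselective 1,6-C–H insertion into the ortho-methoxy group. This forms the ring and the only stereocentre (3S) in one operation. The precursor comes from two simple arenes by ketone α-arylation and diazo transfer.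

Key step: step 6

Remark on the chemistry: the stereocentre of the target as drawn is (3S) (CIP order C4 > C2 > C1' > H). The sense of induction of Rh2(PTAD)4 on this substrate class would be shown by the first run, which settles the choice between the two commercially available antipodes. Compounds 1, 3 and 5 are assumed to be purchased.

Step 1
Reactants: 1 1-(2,4-dimethoxyphenyl)ethan-1-one
Product: 2 1-(5-bromo-2,4-dimethoxyphenyl)ethan-1-one
Conditions: NBS (1.05 equiv), MeCN, 0 °C to rt, dark
Reagents that add atoms: N-bromosuccinimide, O=C1CCC(=O)N1Br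
Why: Electrophilic aromatic bromination should go to C5, the only unhindered position that is para to one methoxy group and ortho to the other, and in MeCN without acid or radical initiator ring bromination should outpace α-bromination of the ketone.

Step 2
Reactants: 2 1-(5-bromo-2,4-dimethoxyphenyl)ethan-1-one; 3 tributyl(3-methylbut-2-en-1-yl)stannane
Product: 4 1-[2,4-dimethoxy-5-(3-methylbut-2-en-1-yl)phenyl]ethan-1-one
Conditions: Pd(PPh3)4 (5 mol%), DMF, 100 °C; aq. KF work-up
Reagents that add atoms: none
Why: Stille coupling of the aryl bromide with the prenylstannane should deliver the linear 3-methylbut-2-enyl arene, the ketone and methoxy groups being inert to Pd(0).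

Step 3
Reactants: 5 2-bromo-5-methoxyphenol
Product: 6 (2-bromo-5-methoxyphenoxy)(tert-butyl)dimethylsilane
Conditions: TBSCl, imidazole, DMF, rt
Reagents that add atoms: tert-butyldimethylsilyl chloride, CC(C)(C)[Si](C)(C)Cl
Why: Standard O-silylation of a phenol; the silyl group is chosen because it has no C–H bond α to oxygen that could later compete for the carbene and because it can be removed without base.

Step 4
Reactants: 4 1-[2,4-dimethoxy-5-(3-methylbut-2-en-1-yl)phenyl]ethan-1-one; 6 (2-bromo-5-methoxyphenoxy)(tert-butyl)dimethylsilane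
Product: 7 2-[2-(tert-butyldimethylsilyloxy)-4-methoxyphenyl]-1-[2,4-dimethoxy-5-(3-methylbut-2-en-1-yl)phenyl]ethan-1-one
Conditions: Pd2(dba)3 (1.5 mol%), XPhos (6 mol%), K3PO4 (2.5 equiv), toluene, 90 °C
Reagents that add atoms: none
Why: Pd-catalysed α-arylation of a methyl ketone enolate with an aryl bromide; the weak base K3PO4 should spare the aryl silyl ether, and the ortho-substituted aryl group on the product enolate should prevent a second arylation.

Step 5
Reactants: 7 2-[2-(tert-butyldimethylsilyloxy)-4-methoxyphenyl]-1-[2,4-dimethoxy-5-(3-methylbut-2-en-1-yl)phenyl]ethan-1-one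
Product: 8 2-diazo-2-[2-(tert-butyldimethylsilyloxy)-4-methoxyphenyl]-1-[2,4-dimethoxy-5-(3-methylbut-2-en-1-yl)phenyl]ethan-1-one
Conditions: p-ABSA (1.3 equiv), DBU (1.5 equiv), MeCN, 0 °C to rt, dark
Reagents that add atoms: 4-acetamidobenzenesulfonyl azide, CC(=O)Nc1ccc(cc1)S(=O)(=O)N=[N+]=[N-]
Why: Regitz diazo transfer; the methylene of a deoxybenzoin is acidified by both the ketone and the aryl ring, so DBU should suffice without a prior activating group.

Step 6
Reactants: 8 2-diazo-2-[2-(tert-butyldimethylsilyloxy)-4-methoxyphenyl]-1-[2,4-dimethoxy-5-(3-methylbut-2-en-1-yl)phenyl]ethan-1-one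
Product: 9 (3S)-3-[2-(tert-butyldimethylsilyloxy)-4-methoxyphenyl]-7-methoxy-6-(3-methylbut-2-en-1-yl)-2,3-dihydro-4H-chromen-4-one
Conditions: Rh2(PTAD)4 (1 mol%, enantiomer selected for the (3S) product), 4 Å MS, degassed CH2Cl2, syringe-pump addition of 8 (final 0.01 M), rt to 40 °C, dark
Reagents that add atoms: none
Why: Proposed new method: Rh(II) should expel N2 from 8 to give an electrophilic donor/acceptor rhodium carbenoid at the future C3, which takes up one C–H bond of the methoxy group ortho to the ketone in a concerted, asynchronous hydride-transfer/C–C bond-forming insertion, so that the methoxy carbon becomes C2 and the C2–C3 bond is made. The closest known reactions are the Rh(II)-catalysed C–H insertion of 2-alkoxyaryl diazoketones into O–CH2R groups to give 2-substituted chroman-4-ones and the enantioselective insertion of donor/acceptor carbenoids into methyl ethers; insertion of an α-aryl-α-diazoketone into an aryl O–CH3 group has not been shown, hence the label. The pyranone ring closes as a six-membered ring by 1,6-C–H insertion (carbenoid carbon, C=O, two aromatic carbons, O, CH2), the planar aryl ketone holding the methoxy group next to the carbenoid. C3, the only stereocentre, is the former carbenoid carbon, and its configuration is fixed by the face of the rhodium-bound carbene that the C–H bond reaches, which the chiral pocket of the phthalimido carboxylate ligands controls (catalyst control). The step needs chemoselectivity for this one C–H bond: the C7 and C4' methoxy groups cannot reach the carbenoid, the silyl group on O2' has no C–H α to oxygen and so shuts off the otherwise favoured 1,5-insertion to a dihydrobenzofuran, an oxonium ylide at the methoxy oxygen has no easy exit (methyl migrates poorly) and should revert, and the trisubstituted prenyl alkene can only react intermolecularly, which slow addition at high dilution suppresses.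

Step 7
Reactants: 9 (3S)-3-[2-(tert-butyldimethylsilyloxy)-4-methoxyphenyl]-7-methoxy-6-(3-methylbut-2-en-1-yl)-2,3-dihydro-4H-chromen-4-one
Product: 10 (3S)-3-(2-hydroxy-4-methoxyphenyl)-7-methoxy-6-(3-methylbut-2-en-1-yl)-2,3-dihydro-4H-chromen-4-one
Conditions: TBAF (1.1 equiv), AcOH (1.3 equiv), THF, 0 °C
Reagents that add atoms: none
Why: Fluoride-mediated cleavage of a phenolic silyl ether; acetic acid buffers the phenoxide so that the C3 stereocentre, α to the ketone and benzylic, should not epimerise, and the prenyl group is untouched.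

**Compound list**

1 | 1-(2,4-dimethoxyphenyl)ethan-1-one (2',4'-dimethoxyacetophenone) | CC(=O)c1ccc(OC)cc1OC | starting material
2 | 1-(5-bromo-2,4-dimethoxyphenyl)ethan-1-one | CC(=O)c1cc(Br)c(OC)cc1OC | intermediate
3 | tributyl(3-methylbut-2-en-1-yl)stannane (prenyltributyltin) | CCCC[Sn](CCCC)(CCCC)CC=C(C)C | starting material
4 | 1-[2,4-dimethoxy-5-(3-methylbut-2-en-1-yl)phenyl]ethan-1-one | CC(=O)c1cc(CC=C(C)C)c(OC)cc1OC | intermediate
5 | 2-bromo-5-methoxyphenol | COc1ccc(Br)c(O)c1 | starting material
6 | (2-bromo-5-methoxyphenoxy)(tert-butyl)dimethylsilane | COc1ccc(Br)c(O[Si](C)(C)C(C)(C)C)c1 | intermediate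
7 | 2-[2-(tert-butyldimethylsilyloxy)-4-methoxyphenyl]-1-[2,4-dimethoxy-5-(3-methylbut-2-en-1-yl)phenyl]ethan-1-one | COc1ccc(CC(=O)c2cc(CC=C(C)C)c(OC)cc2OC)c(O[Si](C)(C)C(C)(C)C)c1 | intermediate
8 | 2-diazo-2-[2-(tert-butyldimethylsilyloxy)-4-methoxyphenyl]-1-[2,4-dimethoxy-5-(3-methylbut-2-en-1-yl)phenyl]ethan-1-one | COc1ccc(C(=[N+]=[N-])C(=O)c2cc(CC=C(C)C)c(OC)cc2OC)c(O[Si](C)(C)C(C)(C)C)c1 | intermediate
9 | (3S)-3-[2-(tert-butyldimethylsilyloxy)-4-methoxyphenyl]-7-methoxy-6-(3-methylbut-2-en-1-yl)-2,3-dihydro-4H-chromen-4-one | COc1ccc([C@H]2COc3cc(OC)c(CC=C(C)C)cc3C2=O)c(O[Si](C)(C)C(C)(C)C)c1 | intermediate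
10 | (3S)-3-(2-hydroxy-4-methoxyphenyl)-7-methoxy-6-(3-methylbut-2-en-1-yl)-2,3-dihydro-4H-chromen-4-one | COc1ccc([C@H]2COc3cc(OC)c(CC=C(C)C)cc3C2=O)c(O)c1 | target

**Totals.** Total step count: 7. Longest linear sequence: 6 steps (1 → 2 → 4 → 7 → 8 → 9 → 10; step 3 is a one-step side branch).

**Steps most likely to fail**

Step 6 (Proposed new method). The carbenoid may be captured by the lone pair of the ortho-methoxy oxygen (five-membered oxonium ylide, then methyl shift or demethylation towards a benzofuran-3-one) faster than it inserts into the primary C–H bond, or the insertion may proceed with weak facial discrimination. The fallback uses known chemistry only, sets out from 7 and comes back at 9. Chelation-controlled cleavage of the methoxy group ortho to the ketone (BCl3, CH2Cl2, −78 °C) should give 2-[2-(tert-butyldimethylsilyloxy)-4-methoxyphenyl]-1-[2-hydroxy-4-methoxy-5-(3-methylbut-2-en-1-yl)phenyl]ethan-1-one F1. Condensation with N,N-dimethylformamide dimethyl acetal (toluene, 90 °C) should close this to the isoflavone 3-[2-(tert-butyldimethylsilyloxy)-4-methoxyphenyl]-7-methoxy-6-(3-methylbut-2-en-1-yl)-4H-chromen-4-one F2. Noyori asymmetric transfer hydrogenation with dynamic kinetic resolution (RuCl[(S,S)-TsDPEN](p-cymene), HCO2H/Et3N, EtOAc, 40 °C) should reduce the enone and the ketone to the cis alcohol (3S,4S)-3-[2-(tert-butyldimethylsilyloxy)-4-methoxyphenyl]-7-methoxy-6-(3-methylbut-2-en-1-yl)chroman-4-ol F3. Dess–Martin oxidation (NaHCO3, CH2Cl2, 0 °C) should then return ketone 9 with the C3 configuration intact.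

Step 4. The phenolic silyl group may be lost under hot basic conditions, and the electron-rich, ortho-substituted bromide may couple so slowly that enolate self-condensation takes over. The fallback sets out from 4 and comes back at 7. Ketone 4 would be converted into its silyl enol ether {1-[2,4-dimethoxy-5-(3-methylbut-2-en-1-yl)phenyl]ethenyloxy}trimethylsilane F4 (TMSOTf, Et3N, CH2Cl2, 0 °C). F4 would then be coupled with 6 without added base (Pd(OAc)2, P(t-Bu)3, Bu3SnF, toluene, 85 °C), where a tin enolate formed in the flask is arylated.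

Step 2. Allylic transposition during transmetalation may deliver the 1,1-dimethylallyl (reverse-prenyl) isomer alongside the prenyl arene. The fallback sets out from 2 and comes back at 4. Stille coupling of 2 with allyltributylstannane (Pd(PPh3)4, DMF, 100 °C), which has no regiochemical ambiguity, should give 1-[2,4-dimethoxy-5-(prop-2-en-1-yl)phenyl]ethan-1-one F5. Olefin cross-metathesis with excess 2-methylbut-2-ene (Grubbs second-generation catalyst, CH2Cl2, 40 °C) should then convert the allyl group into the prenyl group of 4.

**Further compounds**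

F1 | step 6 | 2-[2-(tert-butyldimethylsilyloxy)-4-methoxyphenyl]-1-[2-hydroxy-4-methoxy-5-(3-methylbut-2-en-1-yl)phenyl]ethan-1-one | COc1ccc(CC(=O)c2cc(CC=C(C)C)c(OC)cc2O)c(O[Si](C)(C)C(C)(C)C)c1
F2 | step 6 | 3-[2-(tert-butyldimethylsilyloxy)-4-methoxyphenyl]-7-methoxy-6-(3-methylbut-2-en-1-yl)-4H-chromen-4-one | COc1ccc(-c2coc3cc(OC)c(CC=C(C)C)cc3c2=O)c(O[Si](C)(C)C(C)(C)C)c1
F3 | step 6 | (3S,4S)-3-[2-(tert-butyldimethylsilyloxy)-4-methoxyphenyl]-7-methoxy-6-(3-methylbut-2-en-1-yl)chroman-4-ol | COc1ccc([C@H]2COc3cc(OC)c(CC=C(C)C)cc3[C@H]2O)c(O[Si](C)(C)C(C)(C)C)c1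
F4 | step 4 | {1-[2,4-dimethoxy-5-(3-methylbut-2-en-1-yl)phenyl]ethenyloxy}trimethylsilane | C=C(O[Si](C)(C)C)c1cc(CC=C(C)C)c(OC)cc1OC
F5 | step 2 | 1-[2,4-dimethoxy-5-(prop-2-en-1-yl)phenyl]ethan-1-one | CC(=O)c1cc(CC=C)c(OC)cc1OC
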